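**Plan**
- Retrosynthesis: ring C (the 1,2-dioxane) is opened at O–C16 (a hydroperoxide displacing a C16 mesylate) and at C13–O (perhydrolysis of a 13,14-epoxide); the chain is cut at C12–C13 (B-alkyl Suzuki coupling); the C8 methyl and the C9 oxygen are taken back to a C8=C9 enal; rings A and B are cut together at C5–C10 and C8–C9.
- Enabling feature: rings A and B share the C5–C10 bond, C10 is quaternary and C9 carries C11. A C9=C10 β-methyl enal (C11 = CHO), linked through C1–C4 to a C5–C8 diene, therefore folds onto the whole decalin in one intramolecular Diels–Alder reaction.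
- Forward: geraniol gives the acyclic trienal 17; rings A and B form at once (step 11); the C8 methyl and C9 oxygen follow; the C13–C18 vinyl iodide 33 is joined; ring C is closed last; then the acid.
- Stereochemistry: C5 and C10 come from the catalyst-controlled endo cycloaddition; C8 and C9 from α-face attack anti to the C10 methyl; C16 and C17 from an Evans syn-aldol (C16 inverted on ring closure); C13 from a Shi epoxidation followed by invertive perhydrolysis.

Key step: step 11

Numbering: decalin C1–C10 (gem-dimethyl on C4, angular methyl on C10, ring A = C1–C5/C10, ring B = C5–C10); C11–C12 the ethylene link on C9; C13 the methyl-bearing dioxane carbon; C14, C15 the dioxane CH2 groups; C16 the dioxane CH; C17 the α-carbon of the acid; C18 the carboxyl carbon; ring C = O–O–C16–C15–C14–C13. α/β refer to the usual drawing with the C10 methyl β.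

Assumption: the oxazaborolidinium cation is taken to bind the β,β-disubstituted enal as it binds simpler enals (s-trans, formyl C–H···O contact), so that the (R)-prolinol-derived catalyst leaves the C9 Si face open as the (5S,10S) series requires; the antipodal catalyst is equally accessible.

**Step 1**
Reactants: 1 geraniol
Product: 2 geranyl tert-butyldimethylsilyl ether
Conditions: TBSCl, imidazole, CH2Cl2, 0 °C → rt
Reagents that add atoms: tert-butyldimethylsilyl chloride, CC(C)(C)[Si](C)(C)Cl
Why: Silylation of the primary allylic alcohol masks the C11 oxygen through the organometallic steps and can later be removed without harming an enol ester.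

**Step 2**
Reactants: 2 geranyl tert-butyldimethylsilyl ether
Product: 3 6,7-epoxygeranyl tert-butyldimethylsilyl ether (racemic)
Conditions: mCPBA, NaHCO3, CH2Cl2, −20 → 0 °C
Reagents that add atoms: 3-chloroperoxybenzoic acid, O=C(OO)c1cccc(Cl)c1
Why: Prilezhaev epoxidation should pick the more electron-rich distal alkene, the proximal one being deactivated by the allylic silyloxy group; the epoxide stereocentre is excised in step 3.

**Step 3**
Reactants: 3 6,7-epoxygeranyl tert-butyldimethylsilyl ether
Product: 5 (E)-6-[(tert-butyldimethylsilyl)oxy]-4-methylhex-4-en-1-ol, via aldehyde 4 (not isolated)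
Conditions: H5IO6, THF/Et2O, 0 °C; then NaBH4, MeOH, 0 °C
Reagents that add atoms: none
Why: Periodic acid opens the epoxide and cleaves the resulting glycol to the C3 aldehyde with loss of acetone, and borohydride reduction in the same flask gives the primary alcohol.

**Step 4**
Reactants: 5 (E)-6-[(tert-butyldimethylsilyl)oxy]-4-methylhex-4-en-1-ol
Product: 6 (E)-[(6-bromo-3-methylhex-2-enyl)oxy](tert-butyl)dimethylsilane
Conditions: CBr4, PPh3, CH2Cl2, 0 °C
Reagents that add atoms: tetrabromomethane, BrC(Br)(Br)Br
Why: The Appel reaction converts the unhindered primary alcohol into the bromide under neutral conditions that spare the allylic silyl ether.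

**Step 5**
Reactants: 6 (E)-[(6-bromo-3-methylhex-2-enyl)oxy](tert-butyl)dimethylsilane; 7 ethyl 3-methylbut-2-enoate
Product: 10 ethyl (E)-9-[(tert-butyldimethylsilyl)oxy]-3,3,7-trimethylnon-7-enoate, via Grignard reagent 8 (not isolated), via silyl ketene acetal 9 (not isolated)
Conditions: Mg, THF, rt; then CuI (10 mol%), TMSCl, 7, THF, −40 → 0 °C; aq. NH4Cl
Reagents that add atoms: none
Why: Copper-catalysed, chlorosilane-accelerated conjugate addition of the Grignard reagent to the β,β-dimethyl enoate forms the C3–C4 bond and the quaternary C4 with its gem-dimethyl group, and the ketene acetal is hydrolysed on work-up.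

**Step 6**
Reactants: 10 ethyl (E)-9-[(tert-butyldimethylsilyl)oxy]-3,3,7-trimethylnon-7-enoate
Product: 11 (E)-9-[(tert-butyldimethylsilyl)oxy]-3,3,7-trimethylnon-7-enal
Conditions: i-Bu2AlH, CH2Cl2, −78 °C; aq. potassium sodium tartrate (KNaC4H4O6)
Reagents that add atoms: none
Why: Low-temperature partial reduction of the ester stops at the aluminium hemiacetal, which releases the aldehyde (C6) on work-up.

**Step 7**
Reactants: 11 (E)-9-[(tert-butyldimethylsilyl)oxy]-3,3,7-trimethylnon-7-enal; 12 (triphenylphosphoranylidene)acetaldehyde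
Product: 13 (2E,9E)-11-[(tert-butyldimethylsilyl)oxy]-5,5,9-trimethylundeca-2,9-dienal
Conditions: toluene, 80 °C
Reagents that add atoms: none
Why: Wittig olefination with the stabilised formyl ylide adds C7 and C8 as an (E)-enal, and the conjugated product is less reactive toward the ylide than the starting aldehyde.

**Step 8**
Reactants: 13 (2E,9E)-11-[(tert-butyldimethylsilyl)oxy]-5,5,9-trimethylundeca-2,9-dienal
Product: 15 (1E,3E,9E)-11-[(tert-butyldimethylsilyl)oxy]-5,5,9-trimethylundeca-1,3,9-trienyl benzoate, via potassium dienolate 14 (not isolated)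
Conditions: KOtBu, THF, −78 °C; then BzCl, −78 → 0 °C
Reagents that add atoms: benzoyl chloride, O=C(Cl)c1ccccc1
Why: γ-Deprotonation at C5 gives the extended dienolate, and O-acylation of this hard potassium enolate gives the 1-acyloxy diene; the s-trans enal fixes the (1E) enol ester and the bulky C4 substituent the (3E) alkene.

**Step 9**
Reactants: 15 (1E,3E,9E)-11-[(tert-butyldimethylsilyl)oxy]-5,5,9-trimethylundeca-1,3,9-trienyl benzoate
Product: 16 (1E,3E,9E)-11-hydroxy-5,5,9-trimethylundeca-1,3,9-trienyl benzoate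
Conditions: HF·pyridine, pyridine, THF, 0 °C → rt
Reagents that add atoms: none
Why: Buffered fluoride desilylation frees the allylic alcohol without the basic conditions that would cleave the dienyl benzoate.

**Step 10**
Reactants: 16 (1E,3E,9E)-11-hydroxy-5,5,9-trimethylundeca-1,3,9-trienyl benzoate
Product: 17 (2E,8E,10E)-11-(benzoyloxy)-3,7,7-trimethylundeca-2,8,10-trienal
Conditions: MnO2, CH2Cl2, rt
Reagents that add atoms: none
Why: Allylic oxidation with MnO2 gives the (E)-β-methyl enal under neutral conditions that preserve alkene geometry and the enol ester.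

**Step 11**
Reactants: 17 (2E,8E,10E)-11-(benzoyloxy)-3,7,7-trimethylundeca-2,8,10-trienal
Product: 18 8β-benzoyloxy-9β-formyl-4,4,10β-trimethyl-5αH-octal-6-ene (trans-fused)
Conditions: (R)-oxazaborolidine C24H24BNO [from (R)-α,α-diphenylprolinol and tri-o-tolylboroxine] (20 mol%), Tf2NH (18 mol%), CH2Cl2, −78 → −20 °C; aq. NaHCO3
Reagents that add atoms: none
Why: Proposed new method: the triflimide-protonated oxazaborolidine binds the formyl oxygen of the s-trans enal (formyl C–H···O contact), lowers its LUMO and covers one face, and the benzoyloxy diene then adds in a concerted, asynchronous [4+2] cycloaddition that forms C5–C10 and C8–C9. The closest known reaction type is the oxazaborolidinium-catalysed intramolecular Diels–Alder reaction of 2,8,10-trienals that lack a β-substituent, together with thermal and Lewis-acid cycloadditions of β-methyl trienals that build angular methyl groups; untested is only the pairing of the β,β-disubstituted enal with the chiral cation. Ring B is the cyclohexene created by the cycloaddition itself, and ring A closes through the same C5–C10 bond as the six-membered carbocycle that holds the C1–C4 tether in a chair-like array. The endo transition state of the (E)-dienophile gives the trans ring fusion (H5 α, C10 methyl β), the (E)-enal geometry places the C9 formyl group cis to the C10 methyl, the (1E)-enol ester geometry and the endo rule place the C8 benzoate cis to the formyl group, and the catalyst, which blocks the C9 Re face, fixes the absolute sense. The step needs endo selectivity, a single enal face and enough reactivity at the hindered β-carbon; the donor-substituted diene, the strongly acidic cation and the entropic help of the tether should supply them, and the benzoate should tolerate the Lewis acid.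

**Step 12**
Reactants: 18 8β-benzoyloxy-9β-formyl-4,4,10β-trimethyl-5αH-octal-6-ene
Product: 19 8β-benzoyloxy-9β-formyl-4,4,10β-trimethyl-5αH-decalin (trans-fused)
Conditions: H2 (1 atm), Rh/Al2O3 (5 wt%), EtOAc, rt
Reagents that add atoms: none
Why: Heterogeneous hydrogenation saturates the disubstituted C6=C7 alkene, and rhodium on alumina is chosen because it should neither hydrogenolyse the allylic benzoate nor reduce the hindered aldehyde.

**Step 13**
Reactants: 19 8β-benzoyloxy-9β-formyl-4,4,10β-trimethyl-5αH-decalin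
Product: 20 4,4,10β-trimethyl-5αH-octal-8-ene-9-carbaldehyde
Conditions: DBU, CH2Cl2, 0 °C → rt
Reagents that add atoms: none
Why: E1cB elimination is favoured because the axial C9–H (α to the formyl group) and the axial C8 benzoate are antiperiplanar; it gives the conjugated C8=C9 enal and removes the two stereocentres that are not carried on.

**Step 14**
Reactants: 20 4,4,10β-trimethyl-5αH-octal-8-ene-9-carbaldehyde
Product: 21 9-[(triethylsilyloxy)methylidene]-4,4,8α,10β-tetramethyl-5αH-decalin (C9=C11 geometry not defined)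
Conditions: Me2CuLi (from MeLi and CuI), TESCl, THF, −78 → −40 °C; Et3N, pentane
Reagents that add atoms: lithium dimethylcuprate, [Li+].C[Cu-]C; chlorotriethylsilane, CC[Si](Cl)(CC)CC
Why: Chlorosilane-assisted cuprate conjugate addition should deliver the methyl group to C8 on the α face, because the axial C10 methyl covers the β face of the C8=C9 bond; this sets 8α-CH3, and the enolate is trapped on oxygen.

**Step 15**
Reactants: 21 9-[(triethylsilyloxy)methylidene]-4,4,8α,10β-tetramethyl-5αH-decalin
Product: 23 4,4,8α,10β-tetramethyl-9α-(triethylsilyloxy)-5αH-decalin-9β-carbaldehyde, via silyloxy epoxide 22 (not isolated)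
Conditions: mCPBA, NaHCO3, CH2Cl2, −20 → 0 °C
Reagents that add atoms: 3-chloroperoxybenzoic acid, O=C(OO)c1cccc(Cl)c1
Why: In this Rubottom oxidation the peracid should attack the exocyclic enol ether from the α face, anti to the adjacent axial C10 methyl, and the 1,4-silyl shift on ring opening leaves the new tertiary C9 oxygen (α) protected as its triethylsilyl ether.

**Step 16**
Reactants: 23 4,4,8α,10β-tetramethyl-9α-(triethylsilyloxy)-5αH-decalin-9β-carbaldehyde
Product: 24 9β-ethenyl-4,4,8α,10β-tetramethyl-9α-(triethylsilyloxy)-5αH-decalin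
Conditions: Ph3PCH3Br, KN(SiMe3)2, THF, 0 °C → rt
Reagents that add atoms: methyltriphenylphosphonium bromide, C[P+](c1ccccc1)(c1ccccc1)c1ccccc1.[Br-]
Why: Wittig methylenation with the small, salt-free ylide should still reach the hindered non-enolisable aldehyde and supplies C12.

**Step 17**
Reactants: 25 pent-3-yn-1-ol
Product: 26 pent-3-ynal
Conditions: Dess–Martin periodinane, CH2Cl2, 0 °C → rt; used at once
Reagents that add atoms: none
Why: Neutral periodinane oxidation gives the sensitive β,γ-alkynyl aldehyde without base-induced isomerisation to the allene.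

**Step 18**
Reactants: 27 (S)-4-benzyl-3-propionyloxazolidin-2-one; 26 pent-3-ynal
Product: 29 (4S)-4-benzyl-3-[(2S,3R)-3-hydroxy-2-methylhept-5-ynoyl]oxazolidin-2-one, via boron enolate 28 (not isolated)
Conditions: Bu2BOTf, i-Pr2NEt, CH2Cl2, 0 °C; then 26, −78 → 0 °C; H2O2, MeOH, pH 7 buffer
Reagents that add atoms: none
Why: The Evans syn-aldol reaction of the (Z)-boron enolate proceeds through a closed chair transition state in which the (S)-benzyl auxiliary selects the enolate face, setting C17 and the syn C16 carbinol.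

**Step 19**
Reactants: 29 (4S)-4-benzyl-3-[(2S,3R)-3-hydroxy-2-methylhept-5-ynoyl]oxazolidin-2-one
Product: 30 (2R,3R)-2-methylhept-5-yne-1,3-diol
Conditions: LiBH4, MeOH (1 equiv), THF, 0 °C
Reagents that add atoms: none
Why: Reductive cleavage of the imide gives C18 at the alcohol level, so that no β-leaving group sits next to an ester later on, and releases the auxiliary.

**Step 20**
Reactants: 30 (2R,3R)-2-methylhept-5-yne-1,3-diol
Product: 31 (2R,3R)-1-[(tert-butyldiphenylsilyl)oxy]-2-methylhept-5-yn-3-ol
Conditions: TBDPSCl, imidazole, CH2Cl2, 0 °C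
Reagents that add atoms: tert-butyldiphenylsilyl chloride, CC(C)(C)[Si](Cl)(c1ccccc1)c1ccccc1
Why: The bulky silyl chloride should silylate the primary hydroxyl selectively and gives an acid-stable ether that survives the later perhydrolysis.

**Step 21**
Reactants: 31 (2R,3R)-1-[(tert-butyldiphenylsilyl)oxy]-2-methylhept-5-yn-3-ol
Product: 33 (2R,3R,5E)-1-[(tert-butyldiphenylsilyl)oxy]-6-iodo-2-methylhept-5-en-3-ol, via alkenylzirconocene 32 (not isolated)
Conditions: Cp2Zr(H)Cl (2.5 equiv), THF, 50 °C; then I2, THF, 0 °C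
Reagents that add atoms: iodine, II
Why: syn-Hydrozirconation with excess hydride (one equivalent is consumed by the hydroxyl) should equilibrate zirconium to the less hindered methyl-bearing alkyne carbon, and iodinolysis with retention gives the (E)-2-iodoalkene.

**Step 22**
Reactants: 24 9β-ethenyl-4,4,8α,10β-tetramethyl-9α-(triethylsilyloxy)-5αH-decalin; 33 (2R,3R,5E)-1-[(tert-butyldiphenylsilyl)oxy]-6-iodo-2-methylhept-5-en-3-ol
Product: 35 (13E,16R,17R)-18-[(tert-butyldiphenylsilyl)oxy]-9α-(triethylsilyloxy)-16-hydroxy C11–C18 chain alkene on the 4,4,8α,10β-tetramethyl-5αH-decalin, via alkylborane 34 (not isolated)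
Conditions: 9-BBN (9-borabicyclo[3.3.1]nonane), THF, 60 °C; then 33, PdCl2(dppf) [dppf = Fe(C5H4PPh2)2] (5 mol%), AsPh3, Cs2CO3, DMF/THF/H2O, rt
Reagents that add atoms: none
Why: Anti-Markovnikov hydroboration of the vinyl group followed by B-alkyl Suzuki–Miyaura coupling forms C12–C13 with retention of the iodide geometry, giving the (E)-trisubstituted C13=C14 alkene.

**Step 23**
Reactants: 35 coupled alcohol
Product: 36 (13E,16R,17R)-16-methanesulfonate of 35
Conditions: MsCl, Et3N, CH2Cl2, 0 °C
Reagents that add atoms: methanesulfonyl chloride, CS(=O)(=O)Cl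
Why: Sulfonylation of the only free hydroxyl turns C16 into the electrophile for the later ring closure with retention at this stage.

**Step 24**
Reactants: 36 mesylate
Product: 37 (13S,14S,16R,17R)-13,14-epoxide of 36
Conditions: 1,2:4,5-di-O-isopropylidene-β-L-erythro-2,3-hexodiulo-2,6-pyranose (L-fructose-derived ketone, C12H18O6, 30 mol%), KHSO5 (as 2KHSO5·KHSO4·K2SO4), K2CO3, Bu4NHSO4, MeCN/dimethoxymethane/aq. buffer pH 10.5, 0 °C
Reagents that add atoms: potassium peroxymonosulfate, [K+].[O-]S(=O)(=O)OO
Why: In the Shi epoxidation the chiral dioxirane transfers oxygen to one face of the (E)-trisubstituted alkene through a spiro transition state, so the epoxide configuration is set by the reagent and not by the remote stereocentres.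

**Step 25**
Reactants: 37 epoxide
Product: 38 (13R,14S,16R,17R)-13-hydroperoxy-14-hydroxy-16-mesylate
Conditions: H2O2 (anhydrous, in Et2O, 10 equiv), H3PMo12O40 (2 mol%), Et2O, 0 °C → rt
Reagents that add atoms: hydrogen peroxide, OO
Why: Acid-catalysed perhydrolysis of the trisubstituted epoxide should occur at the tertiary C13 from the back side, fixing the C13–O configuration by inversion, while the hindered silyl ether keeps O9 from opening the epoxide itself.

**Step 26**
Reactants: 38 hydroperoxide
Product: 39 (13R,14S,16S,17R)-14-hydroxy-1,2-dioxane (ring C closed)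
Conditions: KOtBu (1.05 equiv), 18-crown-6, toluene, 0 °C
Reagents that add atoms: none
Why: The hydroperoxide, far more acidic than the alcohol, is deprotonated selectively and displaces the C16 mesylate in a 6-exo-tet intramolecular SN2 alkylation with inversion, placing the C12 chain and the C17 side chain both equatorial.

**Step 27**
Reactants: 39 14-hydroxy-1,2-dioxane
Product: 40 14-O-(phenoxythiocarbonyl) derivative of 39
Conditions: PhOC(S)Cl, pyridine, DMAP, CH2Cl2, rt
Reagents that add atoms: O-phenyl chlorothionoformate, S=C(Cl)Oc1ccccc1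
Why: Acylation of the secondary alcohol under non-basic conditions gives the thionocarbonate without forming the C14 alkoxide, which could fragment onto the peroxide.

**Step 28**
Reactants: 40 thionocarbonate
Product: 41 (13S,16S,17R)-18-[(tert-butyldiphenylsilyl)oxy]-9α-(triethylsilyloxy) 1,2-dioxane
Conditions: Bu3SnH (5 equiv, 0.5 M), azobisisobutyronitrile (cat.), toluene, 80 °C
Reagents that add atoms: none
Why: Proposed new method: Barton–McCombie deoxygenation has not been shown on a 1,2-dioxan-4-ol; the C14 radical lies β to the peroxide but inside the ring, where the in-line geometry for homolytic attack on oxygen is not available and C–O β-scission should be slower than hydrogen transfer from concentrated stannane, the closest known reactions being the borohydride demercuration of β-peroxyalkylmercurials (the same radical type) and the standard reduction of secondary thionocarbonates.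

**Step 29**
Reactants: 41 bis-silyl dioxane
Product: 42 (13S,16S,17R)-9α,18-diol
Conditions: HF·pyridine, THF, 0 °C → rt
Reagents that add atoms: none
Why: Acidic fluoride cleaves the primary tert-butyldiphenylsilyl and the tertiary triethylsilyl ether while the dialkyl peroxide, which is base-sensitive but acid-tolerant, is left alone.

**Step 30**
Reactants: 42 diol
Product: 43 CNP0328037.1
Conditions: TEMPO (2,2,6,6-tetramethylpiperidin-1-oxyl, 20 mol%), PhI(OAc)2 (2.5 equiv), MeCN/H2O, rt
Reagents that add atoms: water, O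
Why: Oxoammonium oxidation takes the primary alcohol through the aldehyde hydrate to the acid in one pot, cannot touch the tertiary C9 alcohol, and keeps the β-peroxy aldehyde too short-lived for elimination or C17 epimerisation.

**Compound list**
1 | geraniol | CC(C)=CCC/C(C)=C/CO | starting material
2 | geranyl tert-butyldimethylsilyl ether | CC(C)=CCC/C(C)=C/CO[Si](C)(C)C(C)(C)C | intermediate
3 | 6,7-epoxygeranyl tert-butyldimethylsilyl ether (racemic at the epoxide CH) | CC1(C)OC1CC/C(C)=C/CO[Si](C)(C)C(C)(C)C | intermediate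
4 | (E)-6-[(tert-butyldimethylsilyl)oxy]-4-methylhex-4-enal | O=CCC/C(C)=C/CO[Si](C)(C)C(C)(C)C | intermediate
5 | (E)-6-[(tert-butyldimethylsilyl)oxy]-4-methylhex-4-en-1-ol | OCCC/C(C)=C/CO[Si](C)(C)C(C)(C)C | intermediate
6 | (E)-[(6-bromo-3-methylhex-2-enyl)oxy](tert-butyl)dimethylsilane | BrCCC/C(C)=C/CO[Si](C)(C)C(C)(C)C | intermediate
7 | ethyl 3-methylbut-2-enoate | CCOC(=O)C=C(C)C | starting material
8 | Grignard reagent of 6 | Br[Mg]CCC/C(C)=C/CO[Si](C)(C)C(C)(C)C | intermediate
9 | ethyl trimethylsilyl ketene acetal of 10 (geometry not defined) | CCOC(O[Si](C)(C)C)=CC(C)(C)CCC/C(C)=C/CO[Si](C)(C)C(C)(C)C | intermediate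
10 | ethyl (E)-9-[(tert-butyldimethylsilyl)oxy]-3,3,7-trimethylnon-7-enoate | CCOC(=O)CC(C)(C)CCC/C(C)=C/CO[Si](C)(C)C(C)(C)C | intermediate
11 | (E)-9-[(tert-butyldimethylsilyl)oxy]-3,3,7-trimethylnon-7-enal | O=CCC(C)(C)CCC/C(C)=C/CO[Si](C)(C)C(C)(C)C | intermediate
12 | (triphenylphosphoranylidene)acetaldehyde | O=CC=P(c1ccccc1)(c1ccccc1)c1ccccc1 | starting material
13 | (2E,9E)-11-[(tert-butyldimethylsilyl)oxy]-5,5,9-trimethylundeca-2,9-dienal | O=C/C=C/CC(C)(C)CCC/C(C)=C/CO[Si](C)(C)C(C)(C)C | intermediate
14 | potassium (1E,3E)-dienolate of 13 | [K+].[O-]/C=C/C=C/C(C)(C)CCC/C(C)=C/CO[Si](C)(C)C(C)(C)C | intermediate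
15 | (1E,3E,9E)-11-[(tert-butyldimethylsilyl)oxy]-5,5,9-trimethylundeca-1,3,9-trienyl benzoate | O=C(O/C=C/C=C/C(C)(C)CCC/C(C)=C/CO[Si](C)(C)C(C)(C)C)c1ccccc1 | intermediate
16 | (1E,3E,9E)-11-hydroxy-5,5,9-trimethylundeca-1,3,9-trienyl benzoate | O=C(O/C=C/C=C/C(C)(C)CCC/C(C)=C/CO)c1ccccc1 | intermediate
17 | (2E,8E,10E)-11-(benzoyloxy)-3,7,7-trimethylundeca-2,8,10-trienal | O=C/C=C(\C)CCCC(C)(C)/C=C/C=C/OC(=O)c1ccccc1 | intermediate
18 | 8β-benzoyloxy-9β-formyl-4,4,10β-trimethyl-5αH-octal-6-ene (trans-fused cycloadduct) | O=C[C@H]1[C@@H](OC(=O)c2ccccc2)C=C[C@H]3C(C)(C)CCC[C@]13C | intermediate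
19 | 8β-benzoyloxy-9β-formyl-4,4,10β-trimethyl-5αH-decalin | O=C[C@H]1[C@@H](OC(=O)c2ccccc2)CC[C@H]3C(C)(C)CCC[C@]13C | intermediate
20 | 4,4,10β-trimethyl-5αH-octal-8-ene-9-carbaldehyde | O=CC1=CCC[C@H]3C(C)(C)CCC[C@]13C | intermediate
21 | 9-[(triethylsilyloxy)methylidene]-4,4,8α,10β-tetramethyl-5αH-decalin | CC[Si](CC)(CC)OC=C1[C@H](C)CC[C@H]3C(C)(C)CCC[C@]13C | intermediate
22 | 9α,11-epoxy-11-(triethylsilyloxy) spiro-epoxide of 21 (C11 not defined) | CC[Si](CC)(CC)OC1O[C@@]12[C@H](C)CC[C@H]3C(C)(C)CCC[C@]23C | intermediate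
23 | 4,4,8α,10β-tetramethyl-9α-(triethylsilyloxy)-5αH-decalin-9β-carbaldehyde | O=C[C@@]1(O[Si](CC)(CC)CC)[C@H](C)CC[C@H]3C(C)(C)CCC[C@]13C | intermediate
24 | 9β-ethenyl-4,4,8α,10β-tetramethyl-9α-(triethylsilyloxy)-5αH-decalin | C=C[C@@]1(O[Si](CC)(CC)CC)[C@H](C)CC[C@H]3C(C)(C)CCC[C@]13C | intermediate
25 | pent-3-yn-1-ol | CC#CCCO | starting material
26 | pent-3-ynal | CC#CCC=O | intermediate
27 | (S)-4-benzyl-3-propionyloxazolidin-2-one | CCC(=O)N1[C@@H](Cc2ccccc2)COC1=O | starting material
28 | (Z)-dibutylboron enolate of 27 | CCCCB(CCCC)O/C(=C\C)N1[C@@H](Cc2ccccc2)COC1=O | intermediate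
29 | (4S)-4-benzyl-3-[(2S,3R)-3-hydroxy-2-methylhept-5-ynoyl]oxazolidin-2-one | CC#CC[C@@H](O)[C@H](C)C(=O)N1[C@@H](Cc2ccccc2)COC1=O | intermediate
30 | (2R,3R)-2-methylhept-5-yne-1,3-diol | CC#CC[C@@H](O)[C@H](C)CO | intermediate
31 | (2R,3R)-1-[(tert-butyldiphenylsilyl)oxy]-2-methylhept-5-yn-3-ol | CC#CC[C@@H](O)[C@H](C)CO[Si](c1ccccc1)(c1ccccc1)C(C)(C)C | intermediate
32 | C13 alkenylzirconocene chloride of 31 with O16 bound to a second Cp2ZrCl | C/C(=C\C[C@@H](O[Zr](Cl)(C1C=CC=C1)C1C=CC=C1)[C@H](C)CO[Si](c1ccccc1)(c1ccccc1)C(C)(C)C)[Zr](Cl)(C1C=CC=C1)C1C=CC=C1 | intermediate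
33 | (2R,3R,5E)-1-[(tert-butyldiphenylsilyl)oxy]-6-iodo-2-methylhept-5-en-3-ol | C/C(I)=C\C[C@@H](O)[C@H](C)CO[Si](c1ccccc1)(c1ccccc1)C(C)(C)C | intermediate
34 | B-[2-(decalin-9β-yl)ethyl]-9-borabicyclo[3.3.1]nonane from 24 | C1CCC2CCCC1B2CC[C@@]3(O[Si](CC)(CC)CC)[C@H](C)CC[C@H]4C(C)(C)CCC[C@]34C | intermediate
35 | (13E,16R,17R)-coupled alcohol: 9α-OSiEt3, C13=C14, 16-OH, 18-OSi(t-Bu)Ph2 | C/C(=C\C[C@@H](O)[C@H](C)CO[Si](c1ccccc1)(c1ccccc1)C(C)(C)C)CC[C@@]2(O[Si](CC)(CC)CC)[C@H](C)CC[C@H]3C(C)(C)CCC[C@]23C | intermediate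
36 | (13E,16R,17R)-16-methanesulfonate of 35 | C/C(=C\C[C@@H](OS(C)(=O)=O)[C@H](C)CO[Si](c1ccccc1)(c1ccccc1)C(C)(C)C)CC[C@@]2(O[Si](CC)(CC)CC)[C@H](C)CC[C@H]3C(C)(C)CCC[C@]23C | intermediate
37 | (13S,14S,16R,17R)-13,14-epoxy mesylate | C[C@@]1(CC[C@@]2(O[Si](CC)(CC)CC)[C@H](C)CC[C@H]3C(C)(C)CCC[C@]23C)O[C@H]1C[C@@H](OS(C)(=O)=O)[C@H](C)CO[Si](c1ccccc1)(c1ccccc1)C(C)(C)C | intermediate
38 | (13R,14S,16R,17R)-13-hydroperoxy-14-hydroxy mesylate | C[C@](CC[C@@]2(O[Si](CC)(CC)CC)[C@H](C)CC[C@H]3C(C)(C)CCC[C@]23C)(OO)[C@@H](O)C[C@@H](OS(C)(=O)=O)[C@H](C)CO[Si](c1ccccc1)(c1ccccc1)C(C)(C)C | intermediate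
39 | (13R,14S,16S,17R)-14-hydroxy-1,2-dioxane | C[C@]1(CC[C@@]2(O[Si](CC)(CC)CC)[C@H](C)CC[C@H]3C(C)(C)CCC[C@]23C)OO[C@@H](C[C@@H]1O)[C@H](C)CO[Si](c1ccccc1)(c1ccccc1)C(C)(C)C | intermediate
40 | 14-O-(phenoxythiocarbonyl) derivative of 39 | C[C@]1(CC[C@@]2(O[Si](CC)(CC)CC)[C@H](C)CC[C@H]3C(C)(C)CCC[C@]23C)OO[C@@H](C[C@@H]1OC(=S)Oc1ccccc1)[C@H](C)CO[Si](c1ccccc1)(c1ccccc1)C(C)(C)C | intermediate
41 | (13S,16S,17R)-bis-silyl 1,2-dioxane (9α-OSiEt3, 18-OSi(t-Bu)Ph2) | C[C@]1(CC[C@@]2(O[Si](CC)(CC)CC)[C@H](C)CC[C@H]3C(C)(C)CCC[C@]23C)OO[C@@H](CC1)[C@H](C)CO[Si](c1ccccc1)(c1ccccc1)C(C)(C)C | intermediate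
42 | (13S,16S,17R)-9α,18-diol | C[C@]1(CC[C@@]2(O)[C@H](C)CC[C@H]3C(C)(C)CCC[C@]23C)OO[C@@H](CC1)[C@H](C)CO | intermediate
43 | CNP0328037.1, (5S,8R,9R,10S,13S,16S,17S)-acid | C[C@H](C(=O)O)[C@@H]1CC[C@@](C)(CC[C@@]2(O)[C@H](C)CC[C@H]3C(C)(C)CCC[C@@]32C)OO1 | target

**Step count and risks**
Total: 30 steps. Longest linear sequence: 25 steps (steps 1–16 and 22–30); steps 17–21 build the side-chain iodide.

The three steps most likely to fail:

Step 11. The β,β-disubstituted enal may be too hindered for turnover at low temperature, the chiral cation may discriminate the faces poorly, or the acid may trigger loss of benzoate from the adduct. The fallback sets out from 17 and drops catalyst control: cyclisation by heating in toluene (130 °C, radical inhibitor) or with Me2AlCl at low temperature, a known way to trans-decalins with an angular methyl group from β-methyl trienals, should give the racemic endo cycloadduct F1. Its enantiomers are separated by preparative chromatography on a chiral stationary phase, and the (5S,10S) antipode is 18, where the route is rejoined.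

Step 28. The C14 radical may fragment the neighbouring C–O bond or attack the peroxide faster than it is reduced, so that ring C opens. The fallback sets out from 36 and avoids the 14-oxygen altogether. Mukaiyama–Isayama hydroperoxysilylation (Co(C11H19O2)2, the bis(2,2,6,6-tetramethylheptane-3,5-dionate), with O2 and Et3SiH in 1,2-dichloroethane) places hydrogen on C14 and oxygen on the tertiary C13, giving the triethylsilyl peroxide F2 as both C13 epimers. K2CO3 in MeOH frees the peroxide anion, which displaces the C16 mesylate with inversion. This gives 41 together with its C13 epimer F3, which is removed by chromatography; the route is rejoined at 41. Control at C13 is given up for well-precedented chemistry.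

Step 25. The epoxide opening may lose regiochemical or stereochemical fidelity through partial ionisation at C13, attack at C14, or participation of O9 after loss of the triethylsilyl group. The fallback sets out from 36 and forms the C13–O bond in the ring closure instead. Displacement of the mesylate by H2O2/KOH in MeOH/Et2O (inversion at C16) should give the secondary hydroperoxide F4. Hg(OAc)2 in CH2Cl2 then induces cycloperoxymercuration with Markovnikov attack of the hydroperoxide on C13, closing ring C as the organomercurial F5. NaBH4/NaOH demercuration gives 41 and the C13 epimer F3, separated by chromatography; the route is rejoined at 41.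

**Further compounds**
F1 | step 11 | racemic trans-fused endo cycloadduct (racemate of 18, relative configuration shown) | O=C[C@H]1[C@@H](OC(=O)c2ccccc2)C=C[C@H]3C(C)(C)CCC[C@]13C
F2 | step 28 | C13 triethylsilyl peroxide of the 16-mesylate (both C13 epimers) | CC(CC[C@@]2(O[Si](CC)(CC)CC)[C@H](C)CC[C@H]3C(C)(C)CCC[C@]23C)(OO[Si](CC)(CC)CC)CC[C@@H](OS(C)(=O)=O)[C@H](C)CO[Si](c1ccccc1)(c1ccccc1)C(C)(C)C
F3 | step 28 | C13 epimer of 41 | C[C@@]1(CC[C@@]2(O[Si](CC)(CC)CC)[C@H](C)CC[C@H]3C(C)(C)CCC[C@]23C)OO[C@@H](CC1)[C@H](C)CO[Si](c1ccccc1)(c1ccccc1)C(C)(C)C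
F4 | step 25 | (13E,16S,17R)-16-hydroperoxide from 36 | C/C(=C\C[C@H](OO)[C@H](C)CO[Si](c1ccccc1)(c1ccccc1)C(C)(C)C)CC[C@@]2(O[Si](CC)(CC)CC)[C@H](C)CC[C@H]3C(C)(C)CCC[C@]23C
F5 | step 25 | 14-(acetoxymercurio)-1,2-dioxane (C13 and C14 not defined) | CC1(CC[C@@]2(O[Si](CC)(CC)CC)[C@H](C)CC[C@H]3C(C)(C)CCC[C@]23C)OO[C@@H](CC1[Hg]OC(C)=O)[C@H](C)CO[Si](c1ccccc1)(c1ccccc1)C(C)(C)C
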